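**Retrosynthetic overview**
1. Labels: xanthanolide numbering, primes for the upper half. Ring A = upper lactone, B = upper cycloheptane, C = central cyclohexene (C1′, C2′, C3′, C11, C13, C5′), D = spiro lactone, E = lower cycloheptene.
2. Ring C is closed last: C3′–C4′ (acetyl) by Heck coupling of an enol triflate, C1′–C2′ by aldol of a C11 acetyl group onto the C1′ ketone.
3. The halves are joined at the spiro carbon: C11–C13 by a copper-hydride-catalysed reductive coupling of Morita–Baylis–Hillman carbonate 14 (rings A/B) with α-acetyl lactone 28 (rings D/E).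
4. 14 comes from a bicyclic lactone by allylic oxidation, methylation and hydroxymethylation; 28 comes from the enantiomeric lactone via enone, enol triflate, B-alkyl Suzuki coupling and C-acetylation.
5. Both cis-fused lactones come from one desymmetrised monoacetate (from cyclohepta-1,3-diene) by complementary Ireland and Johnson Claisen rearrangements. Ring order: B and E are bought as the carbocycle, A and D by lactonisation, C last.

Assumption: the lipase gives monoacetate 3 in the absolute configuration drawn; with an enzyme of opposite preference the Ireland and Johnson sequences (step 3 and steps 11–12) are exchanged between the two series.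

**Common steps**

Step 1
Reactants: 1 cyclohepta-1,3-diene
Product: 2 cis-cyclohept-2-ene-1,4-diyl diacetate (meso)
Conditions: Pd(OAc)2 (5 mol%), LiCl (20 mol%), LiOAc, p-benzoquinone (2 equiv), AcOH, 25 °C
Reagents that add atoms: acetic acid CC(=O)O
Why: Bäckvall 1,4-diacetoxylation with divalent palladium; two external acetate attacks anti to the metal (chloride blocks internal delivery) place both acetates cis.

Step 2
Reactants: 2 cis-cyclohept-2-ene-1,4-diyl diacetate
Product: 3 (1S,4R)-4-hydroxycyclohept-2-en-1-yl acetate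
Conditions: Burkholderia cepacia lipase, phosphate buffer pH 7, 25 °C
Reagents that add atoms: none
Why: Enzymatic desymmetrisation; hydrolysis of one enantiotopic acetate fixes the two carbinol centres that become C8′ and C8.

**Upper fragment (rings A/B)**

Step 3
Reactants: 3 (1S,4R)-4-hydroxycyclohept-2-en-1-yl acetate
Product: 6 (3aS,8aR)-3,3a,6,7,8,8a-hexahydro-2H-cyclohepta[b]furan-2-one, via silyl ketene acetal 4 (not isolated), via hydroxy acid 5 (not isolated)
Conditions: LiN(i-Pr)2 (2.2 equiv), Me3SiCl (2.5 equiv), THF, −78 to 60 °C; then 1 M HCl, THF, rt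
Reagents that add atoms: none
Why: Ireland–Claisen rearrangement; the suprafacial [3,3] shift forms C7′–C11′ on the face of the departing oxygen, which is cis to the C8′ oxygen, so acid work-up closes the cis-fused lactone.

Step 4
Reactants: 6 (3aS,8aR)-lactone
Product: 7 (3S,3aR,8aR)-3-(hydroxymethyl)-3,3a,6,7,8,8a-hexahydro-2H-cyclohepta[b]furan-2-one
Conditions: LiN(i-Pr)2 (1.1 equiv), THF, −78 °C; HCHO (gas), −78 to −30 °C; AcOH
Reagents that add atoms: formaldehyde C=O
Why: Lactone enolate aldol with formaldehyde on the convex face of the cis-fused bicycle; this centre is erased in step 23.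

Step 5
Reactants: 7 hydroxymethyl lactone
Product: 8 (3S,3aR,8aR)-3-[(tert-butyldimethylsilyloxy)methyl]-3,3a,6,7,8,8a-hexahydro-2H-cyclohepta[b]furan-2-one
Conditions: TBSCl, imidazole, CH2Cl2, rt
Reagents that add atoms: tert-butyldimethylsilyl chloride CC(C)(C)[Si](C)(C)Cl
Why: Silylation of the primary alcohol masks the future exo-methylene carbon through all enolate and coupling steps.

Step 6
Reactants: 8 silyl ether lactone
Product: 9 (3S,3aR,8aR)-3-[(tert-butyldimethylsilyloxy)methyl]-3,3a,8,8a-tetrahydro-2H-cyclohepta[b]furan-2,6(7H)-dione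
Conditions: Rh2(cap)4 (dirhodium tetracaprolactamate, 1 mol%), t-BuOOH (5 equiv), K2CO3 (0.5 equiv), CH2Cl2, rt
Reagents that add atoms: tert-butyl hydroperoxide CC(C)(C)OO
Why: Allylic C–H oxidation; the tert-butylperoxy radical abstracts H from the unhindered ring CH2 (C1′) in preference to the ring-fusion methine and the mixed peroxide collapses to the enone.

Step 7
Reactants: 9 enone
Product: 10 7-methyl derivative of 9 as a mixture of C7 (C10′) epimers
Conditions: LiN(i-Pr)2 (1.05 equiv), THF, −78 °C; MeI, −78 to −40 °C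
Reagents that add atoms: iodomethane CI
Why: Kinetic cross-conjugated (α′) enolate alkylation; the electrophile enters mainly anti to lactone A, so the mixture is corrected in step 8.

Step 8
Reactants: 10 methyl enone (epimer mixture)
Product: 12 (3S,3aR,7S,8aR)-3-[(tert-butyldimethylsilyloxy)methyl]-7-methyl-3,3a,8,8a-tetrahydro-2H-cyclohepta[b]furan-2,6(7H)-dione, via lithium dienolate 11 (not isolated)
Conditions: LiN(i-Pr)2 (1.1 equiv), THF, −78 °C; AcOH in THF, −78 °C
Reagents that add atoms: none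
Why: Enolate formation then kinetic protonation from the face opposite lactone A pushes the methyl onto the lactone face (C10′ as in the target).

Step 9
Reactants: 12 methyl enone
Product: 13 (3S,3aR,7S,8aR)-3-[(tert-butyldimethylsilyloxy)methyl]-5-(hydroxymethyl)-7-methyl-3,3a,8,8a-tetrahydro-2H-cyclohepta[b]furan-2,6(7H)-dione
Conditions: 37% aq. HCHO, imidazole (1 equiv), THF/H2O, rt
Reagents that add atoms: formaldehyde C=O
Why: Morita–Baylis–Hillman reaction installs C13 on the enone α-carbon (C5′) under conditions too mild to touch the α′ stereocentre.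

Step 10
Reactants: 13 allylic alcohol
Product: 14 tert-butyl carbonate of 13
Conditions: Boc2O, DMAP (10 mol%), CH2Cl2, 0 °C to rt
Reagents that add atoms: di-tert-butyl dicarbonate CC(C)(C)OC(=O)OC(=O)OC(C)(C)C
Why: Acylation turns the allylic alcohol into a leaving group that releases tert-butoxide and CO2 on ionisation.

**Lower fragment (rings D/E)**

Step 11
Reactants: 3 (1S,4R)-4-hydroxycyclohept-2-en-1-yl acetate
Product: 16 methyl 2-[(1R,7S)-7-acetoxycyclohept-2-en-1-yl]acetate, via mixed ketene acetal 15 (not isolated)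
Conditions: MeC(OMe)3 (8 equiv), EtCO2H (10 mol%), 125 °C, MeOH distilled off
Reagents that add atoms: trimethyl orthoacetate CC(OC)(OC)OC
Why: Johnson–Claisen rearrangement at the free hydroxyl; the suprafacial shift forms C7–C11 cis to the retained acetoxy group, which gives the enantiomeric series to step 3.

Step 12
Reactants: 16 acetoxy ester
Product: 18 (3aR,8aS)-3,3a,6,7,8,8a-hexahydro-2H-cyclohepta[b]furan-2-one, via hydroxy ester 17 (not isolated)
Conditions: K2CO3 (0.2 equiv), MeOH, rt; then p-TsOH (cat.), PhMe, 60 °C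
Reagents that add atoms: none
Why: Methanolysis of the acetate then acid-catalysed lactonisation of the cis-γ-hydroxy ester.

Step 13
Reactants: 18 (3aR,8aS)-lactone
Product: 19 (3aR,8aS)-3,3a,8,8a-tetrahydro-2H-cyclohepta[b]furan-2,6(7H)-dione
Conditions: Rh2(cap)4 (1 mol%), t-BuOOH (5 equiv), K2CO3 (0.5 equiv), CH2Cl2, rt
Reagents that add atoms: tert-butyl hydroperoxide CC(C)(C)OO
Why: Allylic C–H oxidation at the ring CH2 (C1), as in step 6.

Step 14
Reactants: 19 enone
Product: 20 7-methyl derivative of 19 as a mixture of C7 (C10) epimers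
Conditions: LiN(i-Pr)2 (1.05 equiv), THF, −78 °C; MeI, −78 to −40 °C
Reagents that add atoms: iodomethane CI
Why: Kinetic α′-enolate methylation, as in step 7.

Step 15
Reactants: 20 methyl enone (epimer mixture)
Product: 22 (3aR,7R,8aS)-7-methyl-3,3a,8,8a-tetrahydro-2H-cyclohepta[b]furan-2,6(7H)-dione, via lithium dienolate 21 (not isolated)
Conditions: LiN(i-Pr)2 (1.1 equiv), THF, −78 °C; AcOH in THF, −78 °C
Reagents that add atoms: none
Why: Kinetic protonation anti to the lactone places the methyl cis to the C8 oxygen (C10 as in the target).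

Step 16
Reactants: 22 methyl enone
Product: 24 (3aS,7R,8aS)-7-methyl-2-oxo-3,3a,4,7,8,8a-hexahydro-2H-cyclohepta[b]furan-6-yl trifluoromethanesulfonate, via triethylsilyl enol ether 23 (not isolated)
Conditions: Et3SiH, RhCl(PPh3)3 (1 mol%), PhMe, 60 °C; then CsF, PhNTf2, DME, rt
Reagents that add atoms: N-phenylbis(trifluoromethanesulfonimide) O=S(=O)(N(c1ccccc1)S(=O)(=O)C(F)(F)F)C(F)(F)F
Why: Ojima 1,4-hydrosilylation gives the enol ether regiospecifically at C1=C5, and fluoride-mediated triflation keeps that position without touching the C10 centre.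

Step 17
Reactants: 24 enol triflate, 25 2-methyl-2-vinyl-1,3-dioxolane
Product: 27 (3aS,7R,8aS)-7-methyl-6-[2-(2-methyl-1,3-dioxolan-2-yl)ethyl]-3,3a,4,7,8,8a-hexahydro-2H-cyclohepta[b]furan-2-one, via B-alkyl-9-BBN 26 (not isolated)
Conditions: 25, 9-BBN, THF, rt; then 24, Pd(dppf)Cl2 (5 mol%), 3 M aq. K3PO4, DMF, 50 °C
Reagents that add atoms: none
Why: Anti-Markovnikov hydroboration then Suzuki–Miyaura B-alkyl coupling forms the C1–C2 bond with the ketone masked as its dioxolane.

Step 18
Reactants: 27 lactone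
Product: 28 (3RS,3aS,7R,8aS)-3-acetyl-7-methyl-6-[2-(2-methyl-1,3-dioxolan-2-yl)ethyl]-3,3a,4,7,8,8a-hexahydro-2H-cyclohepta[b]furan-2-one
Conditions: LiN(i-Pr)2 (2.2 equiv), THF, −78 °C; MeC(O)N(OMe)Me, −78 to 0 °C; AcOH
Reagents that add atoms: N-methoxy-N-methylacetamide CC(=O)N(C)OC
Why: Claisen-type C-acylation of the lactone enolate with a Weinreb amide (stable chelate, no over-addition); the C11 centre is left epimeric because it is reset in step 19.

**Union and endgame**

Step 19
Reactants: 14 tert-butyl carbonate, 28 α-acetyl lactone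
Product: 32 coupled diketone (C11–C13 bond; C11 and C5′ as in the target), via trimethylsilyl enol ether 29 (not isolated), via exo-methylene ketone 30 (not isolated), via silyl enol ether 31 (not isolated)
Conditions: 28, BSA (1.3 equiv), PhMe, rt; then 14, Cu(OAc)2·H2O (5 mol%), 1,2-(Ph2P)2C6H4 (5 mol%), (EtO)2MeSiH (1.2 equiv, syringe pump), 0 °C to rt; then aq. citric acid, THF, 0 °C
Reagents that add atoms: none
Why: Proposed new method: a copper hydride relay in which LCuH adds hydride to C6′ of enone carbonate 14 and the copper enolate expels the carbonate (formal SN2′ reduction) to give exo-methylene ketone 30 and, after loss of CO2, LCuOt-Bu; the alkoxide desilylates 29 to a chelated copper enolate that adds in Michael fashion to 30 on the convex face of the lower bicycle (C13 enters anti to C6/C9, setting the C11 quaternary centre), and the new copper enolate is silylated by the hydrosilane to 31, so CuH is regenerated only after C–C bond formation and slow silane addition suppresses over-reduction of 30; mild acid hydrolysis protonates C5′ from the face opposite lactone A; closest known reactions are Stryker-type CuH conjugate reduction, CuH-catalysed reductive aldol and Michael cyclisations, and copper alkoxide/silyl enolate Mukaiyama–Michael additions.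

Step 20
Reactants: 32 coupled diketone
Product: 33 ring C ketol (C1′ tertiary alcohol, C3′ ketone; trans B/C fusion)
Conditions: LiN(SiMe3)2 (1.1 equiv), THF, −78 to −20 °C, 2 h; AcOH, −78 °C
Reagents that add atoms: none
Why: Intramolecular aldol; only the acetyl methyl is enolised kinetically, and the reversible 6-membered closure settles on the trans-fused ketol (axial OH, C2′ anti to both α-substituents of the C1′ ketone) without enolising C5′, so no retro-Michael occurs.

Step 21
Reactants: 33 ketol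
Product: 34 hydroxy enol triflate (C2′=C3′–OTf)
Conditions: LiN(SiMe3)2 (2.1 equiv), THF, −78 °C; Comins' reagent (1.2 equiv), −78 to −30 °C; AcOH
Reagents that add atoms: N-(5-chloropyridin-2-yl)bis(trifluoromethanesulfonimide) O=S(=O)(N(c1ccc(Cl)cn1)S(=O)(=O)C(F)(F)F)C(F)(F)F
Why: Enolate O-triflation; the C3′ ketone can enolise only toward C2′ because C11 is quaternary, and the lithium aldolate is stable at −78 °C.

Step 22
Reactants: 34 hydroxy enol triflate, 35 butyl vinyl ether
Product: 37 13′-hydroxy-11′,13′-dihydro target (α-hydroxymethyl lactone), via butoxydiene 36 (not isolated)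
Conditions: Pd(OAc)2 (5 mol%), dppp (10 mol%), Et3N, DMF, 80 °C; then 2 M HCl, THF, rt
Reagents that add atoms: water O
Why: Heck reaction by the cationic pathway gives α-selective vinylation of the vinyl ether (C3′–C4′ bond); acid then hydrolyses the enol ether to the acetyl enone, opens the dioxolane and removes the silyl group.

Step 23
Reactants: 37 α-hydroxymethyl lactone
Product: 39 target CNP0195550.1, via mesylate 38 (not isolated)
Conditions: MsCl, Et3N, CH2Cl2, 0 °C; then DBU, rt
Reagents that add atoms: none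
Why: Selective mesylation of the primary alcohol (the tertiary C1′–OH is inert) and E1cB elimination give the α-methylene lactone.

**Compound list**
1 | cyclohepta-1,3-diene | C1=CC=CCCC1 | starting material
2 | cis-cyclohept-2-ene-1,4-diyl diacetate (meso) | CC(=O)O[C@@H]1CCC[C@H](OC(C)=O)C=C1 | intermediate
3 | (1S,4R)-4-hydroxycyclohept-2-en-1-yl acetate | O[C@@H]1CCC[C@H](OC(C)=O)C=C1 | intermediate
4 | O-trimethylsilyl ether / trimethylsilyl ketene acetal of 3 | C[Si](C)(C)O[C@@H]1CCC[C@H](OC(=C)O[Si](C)(C)C)C=C1 | intermediate (not isolated)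
5 | 2-[(1S,7R)-7-hydroxycyclohept-2-en-1-yl]acetic acid | OC(=O)C[C@H]1C=CCCC[C@H]1O | intermediate (not isolated)
6 | (3aS,8aR)-3,3a,6,7,8,8a-hexahydro-2H-cyclohepta[b]furan-2-one (cis-fused) | O=C1C[C@H]2C=CCCC[C@H]2O1 | intermediate
7 | (3S,3aR,8aR)-3-(hydroxymethyl) lactone (CH2OH on the convex face) | OC[C@H]1C(=O)O[C@@H]2CCCC=C[C@H]12 | intermediate
8 | tert-butyldimethylsilyl ether of 7 | CC(C)(C)[Si](C)(C)OC[C@H]1C(=O)O[C@@H]2CCCC=C[C@H]12 | intermediate
9 | upper enone (C6 ketone, C4=C5) | CC(C)(C)[Si](C)(C)OC[C@H]1C(=O)O[C@@H]2CCC(=O)C=C[C@H]12 | intermediate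
10 | 7-methyl upper enone, C7 epimer mixture | CC(C)(C)[Si](C)(C)OC[C@H]1C(=O)O[C@@H]2CC(C)C(=O)C=C[C@H]12 | intermediate
11 | lithium dienolate of 10 | CC(C)(C)[Si](C)(C)OC[C@H]1C(=O)O[C@@H]2CC(C)=C(O[Li])C=C[C@H]12 | intermediate (not isolated)
12 | (3S,3aR,7S,8aR)-7-methyl upper enone (methyl cis to ring oxygen) | CC(C)(C)[Si](C)(C)OC[C@H]1C(=O)O[C@@H]2C[C@H](C)C(=O)C=C[C@H]12 | intermediate
13 | 5-(hydroxymethyl) derivative of 12 | CC(C)(C)[Si](C)(C)OC[C@H]1C(=O)O[C@@H]2C[C@H](C)C(=O)C(CO)=C[C@H]12 | intermediate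
14 | tert-butyl carbonate of 13 | CC(C)(C)[Si](C)(C)OC[C@H]1C(=O)O[C@@H]2C[C@H](C)C(=O)C(COC(=O)OC(C)(C)C)=C[C@H]12 | intermediate
15 | mixed methyl ketene acetal of 3 | C=C(OC)O[C@@H]1CCC[C@H](OC(C)=O)C=C1 | intermediate (not isolated)
16 | methyl 2-[(1R,7S)-7-acetoxycyclohept-2-en-1-yl]acetate | COC(=O)C[C@@H]1C=CCCC[C@@H]1OC(C)=O | intermediate
17 | methyl 2-[(1R,7S)-7-hydroxycyclohept-2-en-1-yl]acetate | COC(=O)C[C@@H]1C=CCCC[C@@H]1O | intermediate (not isolated)
18 | (3aR,8aS)-3,3a,6,7,8,8a-hexahydro-2H-cyclohepta[b]furan-2-one (cis-fused) | O=C1C[C@@H]2C=CCCC[C@@H]2O1 | intermediate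
19 | (3aR,8aS)-3,3a,8,8a-tetrahydro-2H-cyclohepta[b]furan-2,6(7H)-dione | C1C(=O)O[C@H]2CCC(=O)C=C[C@@H]12 | intermediate
20 | 7-methyl lower enone, C7 epimer mixture | C1C(=O)O[C@H]2CC(C)C(=O)C=C[C@@H]12 | intermediate
21 | lithium dienolate of 20 | C1C(=O)O[C@H]2CC(C)=C(O[Li])C=C[C@@H]12 | intermediate (not isolated)
22 | (3aR,7R,8aS)-7-methyl lower enone (methyl cis to ring oxygen) | C1C(=O)O[C@H]2C[C@@H](C)C(=O)C=C[C@@H]12 | intermediate
23 | triethylsilyl enol ether (C5=C6) from 22 | C1C(=O)O[C@H]2C[C@@H](C)C(O[Si](CC)(CC)CC)=CC[C@@H]12 | intermediate (not isolated)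
24 | (3aS,7R,8aS)-enol triflate | C1C(=O)O[C@H]2C[C@@H](C)C(OS(=O)(=O)C(F)(F)F)=CC[C@@H]12 | intermediate
25 | 2-methyl-2-vinyl-1,3-dioxolane | C=CC1(C)OCCO1 | starting material
26 | 9-[2-(2-methyl-1,3-dioxolan-2-yl)ethyl]-9-borabicyclo[3.3.1]nonane | CC1(CCB2C3CCCC2CCC3)OCCO1 | intermediate (not isolated)
27 | (3aS,7R,8aS)-lactone with ketal side chain | C1C(=O)O[C@H]2C[C@@H](C)C(CCC3(C)OCCO3)=CC[C@@H]12 | intermediate
28 | 3-acetyl derivative of 27 (C3 epimers) | CC(=O)C1C(=O)O[C@H]2C[C@@H](C)C(CCC3(C)OCCO3)=CC[C@@H]12 | intermediate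
29 | trimethylsilyl enol ether of 28 (acetyl enol, E/Z) | CC(O[Si](C)(C)C)=C1C(=O)O[C@H]2C[C@@H](C)C(CCC3(C)OCCO3)=CC[C@@H]12 | intermediate (not isolated)
30 | (3S,3aR,7S,8aR)-5-methylene-7-methyl ketone from 14 | CC(C)(C)[Si](C)(C)OC[C@H]1C(=O)O[C@@H]2C[C@H](C)C(=O)C(=C)C[C@H]12 | intermediate (not isolated)
31 | C1′ diethoxymethylsilyl enol ether of 32 | CC(C)(C)[Si](C)(C)OC[C@H]1C(=O)O[C@@H]2C[C@H](C)C(O[Si](C)(OCC)OCC)=C(C[C@]3(C(C)=O)C(=O)O[C@H]4C[C@@H](C)C(CCC5(C)OCCO5)=CC[C@@H]34)C[C@H]12 | intermediate (not isolated)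
32 | coupled diketone (C13 on the face of lactone D anti to C6/C9; H5′ anti to lactone A) | CC(C)(C)[Si](C)(C)OC[C@H]1C(=O)O[C@@H]2C[C@H](C)C(=O)[C@H](C[C@]3(C(C)=O)C(=O)O[C@H]4C[C@@H](C)C(CCC5(C)OCCO5)=CC[C@@H]34)C[C@H]12 | intermediate
33 | ring C ketol (C1′–OH cis to C13 and C14′, trans to H5′) | CC(C)(C)[Si](C)(C)OC[C@H]1C(=O)O[C@@H]2C[C@H](C)[C@@]3(O)CC(=O)[C@@]4(C[C@@H]3C[C@H]12)C(=O)O[C@H]1C[C@@H](C)C(CCC2(C)OCCO2)=CC[C@H]14 | intermediate
34 | hydroxy enol triflate | CC(C)(C)[Si](C)(C)OC[C@H]1C(=O)O[C@@H]2C[C@H](C)[C@@]3(O)C=C(OS(=O)(=O)C(F)(F)F)[C@@]4(C[C@@H]3C[C@H]12)C(=O)O[C@H]1C[C@@H](C)C(CCC2(C)OCCO2)=CC[C@H]14 | intermediate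
35 | butyl vinyl ether | C=COCCCC | starting material
36 | 3′-(1-butoxyvinyl) diene | CC(C)(C)[Si](C)(C)OC[C@H]1C(=O)O[C@@H]2C[C@H](C)[C@@]3(O)C=C(C(=C)OCCCC)[C@@]4(C[C@@H]3C[C@H]12)C(=O)O[C@H]1C[C@@H](C)C(CCC2(C)OCCO2)=CC[C@H]14 | intermediate (not isolated)
37 | 13′-hydroxy-11′,13′-dihydro target | OC[C@H]1C(=O)O[C@@H]2C[C@H](C)[C@@]3(O)C=C(C(C)=O)[C@@]4(C[C@@H]3C[C@H]12)C(=O)O[C@H]1C[C@@H](C)C(CCC(C)=O)=CC[C@H]14 | intermediate
38 | 13′-mesylate of 37 | CS(=O)(=O)OC[C@H]1C(=O)O[C@@H]2C[C@H](C)[C@@]3(O)C=C(C(C)=O)[C@@]4(C[C@@H]3C[C@H]12)C(=O)O[C@H]1C[C@@H](C)C(CCC(C)=O)=CC[C@H]14 | intermediate (not isolated)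
39 | CNP0195550.1 | C=C1C(=O)O[C@@H]2C[C@H](C)[C@@]3(O)C=C(C(C)=O)[C@@]4(C[C@@H]3C[C@H]12)C(=O)O[C@H]1C[C@@H](C)C(CCC(C)=O)=CC[C@H]14 | target

**Step count**
Total: 23 steps. Longest linear sequence: 15 steps (1, 2, 3–10, 19–23; the branch 11–18 is equally long).

**Steps most likely to fail**

Step 19 (the proposed copper hydride relay) may fail through over-reduction of the exo-methylene ketone or direct SN2′ attack of the nucleophile. The fallback sets out from 14 and 28: Pd2(dba)3/dppe in THF at rt effects Tsuji–Trost allylic alkylation of the acetyl lactone by the 2-acyl-π-allyl complex of zerovalent palladium, with the same convex-face attack at C11, to give the coupled enone F1. [(Ph3P)CuH]6 in wet benzene then reduces only the enone C=C, and the route is rejoined at 32.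

Step 6 (allylic oxidation) may give regioisomeric enones by attack at the ring-fusion methine. The fallback sets out from 8: SeO2 (0.5 equiv)/t-BuOOH in CH2Cl2 hydroxylates by an ene reaction and [2,3]-shift, which prefers CH2 over CH, to give the C6 allylic alcohol F2, and Dess–Martin periodinane returns to 9. The mirror-image substrate 18 of step 13 would be treated the same way through the lower-series allylic alcohol F3, coming back at 19.

Step 20 (aldol) may give the cis-fused ketol or suffer retro-Michael cleavage. The fallback sets out from 32: LiN(SiMe3)2/Me3SiCl at −78 °C gives the acetyl trimethylsilyl enol ether F4. Catalytic TASF in THF at −78 to −40 °C then closes ring C by a fluoride-triggered silyl-transfer aldol that traps the aldolate irreversibly as the O-trimethylsilyl ketol F5, and aqueous citric acid returns to 33.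

**Further compounds**
F1 | step 19 | coupled enone (C5′=C6′) from Tsuji–Trost alkylation | CC(C)(C)[Si](C)(C)OC[C@H]1C(=O)O[C@@H]2C[C@H](C)C(=O)C(C[C@]3(C(C)=O)C(=O)O[C@H]4C[C@@H](C)C(CCC5(C)OCCO5)=CC[C@@H]34)=C[C@H]12
F2 | step 6 | C6 allylic alcohol of 8 (C6 epimers) | CC(C)(C)[Si](C)(C)OC[C@H]1C(=O)O[C@@H]2CCC(O)C=C[C@H]12
F3 | step 6 | C6 allylic alcohol of 18 (C6 epimers) | C1C(=O)O[C@H]2CCC(O)C=C[C@@H]12
F4 | step 20 | acetyl trimethylsilyl enol ether of 32 | CC(C)(C)[Si](C)(C)OC[C@H]1C(=O)O[C@@H]2C[C@H](C)C(=O)[C@H](C[C@]3(C(=C)O[Si](C)(C)C)C(=O)O[C@H]4C[C@@H](C)C(CCC5(C)OCCO5)=CC[C@@H]34)C[C@H]12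
F5 | step 20 | O-trimethylsilyl ether of ketol 33 | CC(C)(C)[Si](C)(C)OC[C@H]1C(=O)O[C@@H]2C[C@H](C)[C@@]3(O[Si](C)(C)C)CC(=O)[C@@]4(C[C@@H]3C[C@H]12)C(=O)O[C@H]1C[C@@H](C)C(CCC2(C)OCCO2)=CC[C@H]14
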